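Amounts first: the flask asked about is Sunday's own flask, followed further, so its readings are read directly as percentages of its charge.

- Sunday's: starting complex 0.10 M; gas 3.2 mM (held); the very flask that is asked about, followed so far
- flask: starting complex 0.10 M; gas 3.2 mM (held); time 15 min

- Sunday's (time / min: complex with one exchanged / %): 1.00: 30.9; 1.33: 28.0; 2.00: 23.1; 3.00: 20.2; 5.00: 19.3; 8.00: 18.4; 12.0: 18.8

(scatter of a reading: 0.3 percentage points)

- south-west: at 15 min take out 90% of the complex with one exchanged then present, then wait 30 min
- north: change nothing and wait 30 min more
- east: at 15 min add starting complex, 50.0% of the amount charged, then wait 30 min

* complex with one exchanged, in percent of the starting complex first charged, at 15 min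
* what to do for the largest gain in complex with one exchanged; "none" if nothing gains more than 2 percentage points (south-west / north / east / none)
* complex with one exchanged present, with what was taken out counted in, in percent of the starting complex first charged, after south-west
* complex with one exchanged present, with what was taken out counted in, in percent of the starting complex first charged, after north

- what is taken out of complex with one exchanged is counted as made
- at the start none of the gas is in solution
- additions bring no volume worth counting

The complex with one exchanged falls from 30.9% at 1.00 min, but from 5.00 min on the readings wander about a level. Their mean is 18.8%, and I name it the plateau share: the part of the complex in the flask that, as these readings show it, stands as complex with one exchanged after the fall has ended.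

The excess over it shrinks from 12 percentage points to 1.4 points by 3.00 min, a half-life read at 0.636 min. So 30 min of waiting is long enough, and north stays at the plateau share. I assume that share holds in this flask when its total changes.

South-west removes 16.9%. A first go refills to the plateau share, giving 35.7% counted. But 83.0% of the complex remains, so I go round once more: 15.6% present, 32.6% counted. East gives 28.2%, less than that, so I choose south-west.

The forecast says that what remains after south-west “re-equilibrates within minutes”. It gives 18.7% now (18.3% to 19.1%), 18.7% after north and 32.4% after south-west (28% to 34%), and chooses south-west. My 32.6% stands slightly higher.

The flask gives 18.8% now, 18.6% after north and 32.3% after south-west, whose gain of 13 points is the largest.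

    starting complex + incoming ligand ⇌ leaving ligand + complex with one exchanged (K = 16.9, k = 9.09 /M/s)
    complex with one exchanged + incoming ligand ⇌ leaving ligand + complex with two exchanged (K = 32.0, k = 4.97 /M/s)
    complex with two exchanged + incoming ligand ⇌ leaving ligand + complex with three exchanged (K = 53.9, k = 6.50 /M/s)
    gas ⇌ incoming ligand, rate k4*(csat - [incoming ligand]) (kL = 1.79 /s)
    complex with one exchanged → over-reaction product (k = 3.05 × 10⁻⁵ /s)

In this flask, half the turnover of the first exchange up to 15 min is done by 0.325 min, far earlier. At 15 min its backward rate stands at >99.9% of its forward rate, so this step runs back about as fast as it runs forward, the mark of thermodynamic control. For the neighbour charged with 0.40 M of starting complex, the plateau share gives 18.8% of its own charge; computed, that neighbour holds 17.1% at 15 min, somewhat less.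

The earlier runs and the new flask stem from a simulated flask for an exercise, noise included.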